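The synthesis rests on cutting the hindered biaryl bond between C2' of ring B (first flavanone) and C8'' of ring D (phloroglucinol ring of the second flavanone). The key step exploits two features. C8'' lies between two oxygens (O1'' and 7''-OMe), which guide iodination and ease zinc insertion. C2' lies between C1' and 3'-OMe, a position that can be bought as a bromide. The precursors are two complete, MOM-protected (2S)-flavanones, an 8-iodide and a 2'-bromide, both grown from one acetophenone and resolved by transfer hydrogenation. A neutral Negishi coupling unites them in one operation and builds the tetra-ortho-substituted axis while sparing both base-labile C2 centres. Acid then frees the three phenols.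

Key step: step 8

Locants: the first flavanone has rings A (benzo), C (pyranone) and B (aryl, primed locants). The second has rings D (benzo), E (pyranone) and F (syringyl), and its locants carry a double prime.

Assumption: the SMILES fixes C2 and C2'' as S but leaves the sense of the C2'–C8'' axis open, so the axis is not treated as a stereochemical goal. If the coupling gives two atropisomers, both fit the structure as drawn, and they would be separated at 14.

Step 1
Reactants: 1 1-(2,6-dihydroxy-4-methoxyphenyl)ethanone
Product: 2 1-[2-hydroxy-4-methoxy-6-(methoxymethoxy)phenyl]ethanone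
Conditions: MOMCl (1.1 equiv), iPr2NEt, CH2Cl2, 0 °C to rt
Reagents that add atoms: chloromethyl methyl ether (MOMCl), COCCl
Why: In this O-alkylation (MOM protection), once one of the two equivalent phenols is capped the other is held in a strong hydrogen bond to the acetyl oxygen and resists a second alkylation, so the mono-ether should prevail.

Step 2
Reactants: 2 1-[2-hydroxy-4-methoxy-6-(methoxymethoxy)phenyl]ethanone; 3 2-bromo-3,4-dimethoxybenzaldehyde
Product: 5 rac-2-(2-bromo-3,4-dimethoxyphenyl)-7-methoxy-5-(methoxymethoxy)chroman-4-one, via bromochalcone 4 (not isolated)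
Conditions: KOH, EtOH/H2O, rt; then AcOH to pH 6, reflux
Reagents that add atoms: none
Why: A Claisen–Schmidt condensation gives the (E)-chalcone, and in the acetate buffer formed in the flask the free phenol closes ring C by a 6-endo-trig oxa-Michael addition, which is favoured for 6'-alkoxychalcones; C2 is formed racemic here and is resolved in step 3.

Step 3
Reactants: 5 rac-2-(2-bromo-3,4-dimethoxyphenyl)-7-methoxy-5-(methoxymethoxy)chroman-4-one
Product: 6 (2S)-2-(2-bromo-3,4-dimethoxyphenyl)-7-methoxy-5-(methoxymethoxy)chroman-4-one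
Conditions: RuCl[(R,R)-TsDPEN](p-cymene) (1 mol %), HCO2H/NEt3 (5:2), EtOAc, rt, stopped just past half conversion; chromatography
Reagents that add atoms: none
Why: This is a kinetic resolution by Noyori–Ikariya asymmetric transfer hydrogenation, a known way to enantiopure flavanones: the (R,R)-catalyst makes the (4R)-carbinol, which matches the inherent 2,4-cis hydride delivery only in the (2R)-ketone, so that enantiomer should be consumed as the polar (2R,4R)-flavan-4-ol while the (2S)-ketone stays behind, and the acidic formate medium does not open ring C.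

Step 4
Reactants: 2 1-[2-hydroxy-4-methoxy-6-(methoxymethoxy)phenyl]ethanone
Product: 7 1-[2-hydroxy-3-iodo-4-methoxy-6-(methoxymethoxy)phenyl]ethanone
Conditions: BnMe3N·ICl2 (1.05 equiv), CaCO3, CH2Cl2/MeOH, rt
Reagents that add atoms: benzyltrimethylammonium dichloroiodate, C[N+](C)(C)Cc1ccccc1.Cl[I-]Cl
Why: In this electrophilic aromatic iodination the dichloroiodate reagent attacks chelated phenols ortho to the free hydroxyl group, here C3 between OH and OMe, and CaCO3 takes up HCl so that the MOM acetal is kept.

Step 5
Reactants: 8 syringaldehyde (4-hydroxy-3,5-dimethoxybenzaldehyde)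
Product: 9 3,5-dimethoxy-4-(methoxymethoxy)benzaldehyde
Conditions: MOMCl, iPr2NEt, CH2Cl2, 0 °C to rt
Reagents that add atoms: chloromethyl methyl ether (MOMCl), COCCl
Why: MOM protection of the only phenol is needed because the free phenoxide would deactivate the aldehyde in the aldol step and would later protonate the arylzinc.

Step 6
Reactants: 7 1-[2-hydroxy-3-iodo-4-methoxy-6-(methoxymethoxy)phenyl]ethanone; 9 3,5-dimethoxy-4-(methoxymethoxy)benzaldehyde
Product: 11 rac-2-[3,5-dimethoxy-4-(methoxymethoxy)phenyl]-8-iodo-7-methoxy-5-(methoxymethoxy)chroman-4-one, via iodochalcone 10 (not isolated)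
Conditions: KOH, EtOH/H2O, rt; then AcOH to pH 6, reflux
Reagents that add atoms: none
Why: A Claisen–Schmidt condensation is followed by a 6-endo-trig oxa-Michael closure of ring E; only the one free phenol, the one next to iodine, can close, which places iodine at C8'', and C2'' is formed racemic and resolved in step 7.

Step 7
Reactants: 11 rac-2-[3,5-dimethoxy-4-(methoxymethoxy)phenyl]-8-iodo-7-methoxy-5-(methoxymethoxy)chroman-4-one
Product: 12 (2S)-2-[3,5-dimethoxy-4-(methoxymethoxy)phenyl]-8-iodo-7-methoxy-5-(methoxymethoxy)chroman-4-one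
Conditions: RuCl[(R,R)-TsDPEN](p-cymene) (1 mol %), HCO2H/NEt3 (5:2), EtOAc, rt, stopped just past half conversion; chromatography
Reagents that add atoms: none
Why: The same kinetic resolution by asymmetric transfer hydrogenation as in step 3 applies: the (2R)-ketone is the matched substrate of the (R,R)-catalyst and should be reduced to the (2R,4R)-carbinol, which leaves the (2S)-ketone, and aryl iodides are normally inert to the ruthenium hydride.

Step 8
Reactants: 12 (2S)-2-[3,5-dimethoxy-4-(methoxymethoxy)phenyl]-8-iodo-7-methoxy-5-(methoxymethoxy)chroman-4-one; 6 (2S)-2-(2-bromo-3,4-dimethoxyphenyl)-7-methoxy-5-(methoxymethoxy)chroman-4-one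
Product: 14 (2S,2''S)-tris-O-MOM C2'–C8'' biflavanone, via arylzinc iodide 13 (not isolated)
Conditions: 12, Zn dust (activated with BrCH2CH2Br and TMSCl), LiCl, THF, 50 °C; solution decanted from excess Zn; then 6, PdCl2(IPent)(3-chloropyridine) (4 mol %; IPent = 1,3-bis[2,6-di(pentan-3-yl)phenyl]imidazol-2-ylidene), THF/NMP, rt to 50 °C
Reagents that add atoms: none
Why: Zinc inserts into the C8''–I bond of 12, helped by LiCl and by the flanking oxygens O1'' and 7''-OMe, and bromide 6 is added only afterwards, so each halide has one role; zerovalent palladium bearing the bulky carbene then adds oxidatively to the C2'–Br bond, the arylzinc transmetalates to the divalent arylpalladium bromide, and reductive elimination, driven by the flexible bulk of the ligand, forms the C2'–C8'' bond. The closest known reaction type is the low-temperature Negishi coupling used for functionalised tetra-ortho-substituted biaryls. No ring is closed. No new stereocentre arises; the new axis is stereogenic, is biased only by the neighbouring C2 centre of 6, and its sense is not part of the target structure. The step needs site selectivity, which the positions of iodine and bromine fix (C6'' and C6' carry only hydrogen), and retention at C2 and C2'', which the neutral, base-free medium secures because retro-oxa-Michael opening of a flavanone starts with enolisation at C3. Ketones, MOM acetals and aryl methyl ethers are inert to arylzinc halides.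

Step 9
Reactants: 14 (2S,2''S)-tris-O-MOM C2'–C8'' biflavanone
Product: 15 target, (2S)-5-hydroxy-2-{2-[(2S)-5-hydroxy-2-(4-hydroxy-3,5-dimethoxyphenyl)-7-methoxy-4-oxochroman-8-yl]-3,4-dimethoxyphenyl}-7-methoxychroman-4-one
Conditions: HCl (3 M), MeOH, 40 °C
Reagents that add atoms: none
Why: Acid-catalysed acetal exchange with methanol removes all three MOM groups, and flavanones hold their C2 configuration in mild acid because ring opening needs an enolate.

Compound list
1 | 1-(2,6-dihydroxy-4-methoxyphenyl)ethanone | CC(=O)c1c(O)cc(OC)cc1O | starting material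
2 | 1-[2-hydroxy-4-methoxy-6-(methoxymethoxy)phenyl]ethanone | CC(=O)c1c(O)cc(OC)cc1OCOC | intermediate
3 | 2-bromo-3,4-dimethoxybenzaldehyde | O=Cc1ccc(OC)c(OC)c1Br | starting material
4 | (E)-3-(2-bromo-3,4-dimethoxyphenyl)-1-[2-hydroxy-4-methoxy-6-(methoxymethoxy)phenyl]prop-2-en-1-one (bromochalcone) | COCOc1cc(OC)cc(O)c1C(=O)/C=C/c1ccc(OC)c(OC)c1Br | intermediate
5 | rac-2-(2-bromo-3,4-dimethoxyphenyl)-7-methoxy-5-(methoxymethoxy)chroman-4-one | COc1cc(OCOC)c2c(c1)OC(c1ccc(OC)c(OC)c1Br)CC2=O | intermediate
6 | (2S)-2-(2-bromo-3,4-dimethoxyphenyl)-7-methoxy-5-(methoxymethoxy)chroman-4-one | COc1cc(OCOC)c2c(c1)O[C@H](c1ccc(OC)c(OC)c1Br)CC2=O | intermediate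
7 | 1-[2-hydroxy-3-iodo-4-methoxy-6-(methoxymethoxy)phenyl]ethanone | CC(=O)c1c(O)c(I)c(OC)cc1OCOC | intermediate
8 | syringaldehyde | COc1cc(C=O)cc(OC)c1O | starting material
9 | 3,5-dimethoxy-4-(methoxymethoxy)benzaldehyde | COCOc1c(OC)cc(C=O)cc1OC | intermediate
10 | (E)-3-[3,5-dimethoxy-4-(methoxymethoxy)phenyl]-1-[2-hydroxy-3-iodo-4-methoxy-6-(methoxymethoxy)phenyl]prop-2-en-1-one (iodochalcone) | COCOc1cc(OC)c(I)c(O)c1C(=O)/C=C/c1cc(OC)c(OCOC)c(OC)c1 | intermediate
11 | rac-2-[3,5-dimethoxy-4-(methoxymethoxy)phenyl]-8-iodo-7-methoxy-5-(methoxymethoxy)chroman-4-one | COc1cc(OCOC)c2c(c1I)OC(c1cc(OC)c(OCOC)c(OC)c1)CC2=O | intermediate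
12 | (2S)-2-[3,5-dimethoxy-4-(methoxymethoxy)phenyl]-8-iodo-7-methoxy-5-(methoxymethoxy)chroman-4-one | COc1cc(OCOC)c2c(c1I)O[C@H](c1cc(OC)c(OCOC)c(OC)c1)CC2=O | intermediate
13 | C8''-arylzinc iodide of 12 | COc1cc(OCOC)c2c(c1[Zn]I)O[C@H](c1cc(OC)c(OCOC)c(OC)c1)CC2=O | intermediate
14 | (2S,2''S)-tris-O-MOM C2'–C8'' biflavanone | COc1cc(OCOC)c2c(c1)O[C@H](c1ccc(OC)c(OC)c1-c1c(OC)cc(OCOC)c3c1O[C@H](c1cc(OC)c(OCOC)c(OC)c1)CC3=O)CC2=O | intermediate
15 | CNP0229789.1, (2S,2''S)-biflavanone | COc1cc(O)c2c(c1)O[C@H](c1ccc(OC)c(OC)c1-c1c(OC)cc(O)c3c1O[C@H](c1cc(OC)c(O)c(OC)c1)CC3=O)CC2=O | target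

Total step count: 9. Longest linear sequence: 6 steps (1, 4, 6, 7, 8, 9, from compound 1).

Steps most likely to fail

Step 8. Several things may go wrong:
- Zinc insertion may be slow at the crowded, electron-rich C8''–I bond.
- The arylzinc may be protonated.
- Transmetalation or reductive elimination may stall at the tetra-ortho-substituted palladium centre.
- Zinc salts may assist a ring opening that erodes C2.

Fallback: the union is moved to the flavan-4-ol oxidation level, where C2 can no longer epimerise and a basic Suzuki–Miyaura coupling is allowed. It sets out from 6 and 12. NaBH4 in MeOH reduces each ketone to the 2,4-cis alcohol, giving the (2S,4S)-bromoflavan-4-ol F1 and the (2S,4S)-iodoflavan-4-ol F2. F1 is treated with n-BuLi (2.2 equiv, THF, −78 °C) and 2-isopropoxy-4,4,5,5-tetramethyl-1,3,2-dioxaborolane to give the C2'-pinacol boronate F3. F3 and F2 are coupled with PdCl2(IPent)(3-chloropyridine) and KOH in dioxane at 65 °C to the bis(flavan-4-ol) F4. Dess–Martin periodinane in CH2Cl2 then oxidises both carbinols, and the route is rejoined at 14.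

Step 7. The catalyst may discriminate poorly between the enantiomers because the peri 5''-OMOM group slows hydride transfer. The (S)-ketone may also be slowly reduced past half conversion, or iodine may be lost by transfer hydrogenolysis. Fallback: catalytic resolution is replaced by physical separation. It sets out from 11. Preparative HPLC on an amylose tris(3,5-dimethylphenylcarbamate) phase gives 12 directly, where the route is rejoined. The (2R)-iodoflavanone F5 is racemised through chalcone 10 with NaOAc in hot EtOH and returned to 11. The same measure would serve for 5 to 6.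

Step 4. Iodination may attack para to the free phenol (C5 instead of C3), may occur twice, or may be accompanied by acid loss of the MOM group. Fallback: symmetry, not directing effects, decides the site. It sets out from 1, in which C3 and C5 are equivalent, so mono-iodination (BnMe3N·ICl2, CaCO3, CH2Cl2/MeOH) can give only 1-(2,6-dihydroxy-3-iodo-4-methoxyphenyl)ethanone F6. Its dianion (NaH, 2.1 equiv, DMF, 0 °C) is then alkylated with one equivalent of MOMCl at the more basic and less crowded phenoxide remote from iodine, which rejoins the route at 7.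

Further compounds
F1 | step 8 | (2S,4S)-2-(2-bromo-3,4-dimethoxyphenyl)-7-methoxy-5-(methoxymethoxy)chroman-4-ol | COc1cc(OCOC)c2c(c1)O[C@H](c1ccc(OC)c(OC)c1Br)C[C@@H]2O
F2 | step 8 | (2S,4S)-2-[3,5-dimethoxy-4-(methoxymethoxy)phenyl]-8-iodo-7-methoxy-5-(methoxymethoxy)chroman-4-ol | COc1cc(OCOC)c2c(c1I)O[C@H](c1cc(OC)c(OCOC)c(OC)c1)C[C@@H]2O
F3 | step 8 | (2S,4S)-2-[3,4-dimethoxy-2-(4,4,5,5-tetramethyl-1,3,2-dioxaborolan-2-yl)phenyl]-7-methoxy-5-(methoxymethoxy)chroman-4-ol | COc1cc(OCOC)c2c(c1)O[C@H](c1ccc(OC)c(OC)c1B1OC(C)(C)C(C)(C)O1)C[C@@H]2O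
F4 | step 8 | (2S,4S,2''S,4''S)-tris-O-MOM C2'–C8'' bis(flavan-4-ol) | COc1cc(OCOC)c2c(c1)O[C@H](c1ccc(OC)c(OC)c1-c1c(OC)cc(OCOC)c3c1O[C@H](c1cc(OC)c(OCOC)c(OC)c1)C[C@@H]3O)C[C@@H]2O
F5 | step 7 | (2R)-2-[3,5-dimethoxy-4-(methoxymethoxy)phenyl]-8-iodo-7-methoxy-5-(methoxymethoxy)chroman-4-one | COc1cc(OCOC)c2c(c1I)O[C@@H](c1cc(OC)c(OCOC)c(OC)c1)CC2=O
F6 | step 4 | 1-(2,6-dihydroxy-3-iodo-4-methoxyphenyl)ethanone | CC(=O)c1c(O)cc(OC)c(I)c1O
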